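At 18 min the reading of the alder run leaves 32.8 mM of the 50.0 mM of substrate it was charged with, bound forms counted, and I carry that leftover, not the rate at the start, over to the oak run.

| setting | larch | birch | alder | cedar | oak |
|---|---|---|---|---|---|
| substrate | 50.0 mM | 30.0 mM | 50.0 mM | 50.0 mM | 17.0 mM |
| reagent | 50.0 mM | 30.0 mM | 150 mM | 50.0 mM | 150 mM |
| free catalyst | 0.100 mM | 0.100 mM | 0.100 mM | 0.100 mM | 0.100 mM |
| target |  |  |  | 15.0 mM |  |
| time |  |  |  |  | 18 min |

| run | time / min | [target] / mM |
|---|---|---|
| larch run | 3.6 | 7.5 |
| larch run | 7.2 | 13.8 |
| larch run | 11 | 17.7 |
| larch run | 14 | 20.9 |
| larch run | 18 | 22.9 |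
| birch run | 3.6 | 5.6 |
| birch run | 7.2 | 9.8 |
| birch run | 11 | 12.1 |
| birch run | 14 | 13.8 |
| birch run | 18 | 15.8 |
| alder run | 3.6 | 3.5 |
| alder run | 7.2 | 7.6 |
| alder run | 11 | 11.1 |
| alder run | 14 | 13.8 |
| alder run | 18 | 17.2 |
| cedar run | 3.6 | 23.9 |
| cedar run | 7.2 | 29.0 |
| cedar run | 11 | 32.1 |
| cedar run | 14 | 35.0 |
| cedar run | 18 | 38.5 |

(readings scatter by 0.4 mM)

- Overall: substrate + reagent -> target, with free catalyst as catalyst.
- Constant volume, constant temperature.
- Readings of a species count what is bound in complexes too.
- An order is taken over about fifteen percent of the charge, up and down.

- order of the initial rate in [substrate], near the charge of the larch run, the rate being that where two percent of its substrate are target (one fixed amount of target, the same in the runs compared)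
- order of the initial rate in [reagent], near the charge of the larch run, the rate being that where two percent of its substrate are target
- the birch run starts with 20.0 mM less of substrate and of reagent than the larch run, and with no target. Compared where both hold the same amount of substrate, once fifteen percent of what the birch run was charged with has turned into target, is the birch run faster, slower or alike (within a tenth)?
- target in the oak run at 18 min, as a share of the substrate charged

The oak run has the alder charge of reagent, 150 mM, against 17.0 mM of substrate. So [reagent] stays high, substrate is the limiting reagent, and I treat its loss as pseudo-first-order. From the leftover, the logarithm of charge over leftover divided by the time gives 0.0234 min⁻¹. This is the alder constant: the fraction of the remaining substrate that turns into target per minute at this [reagent]. The alder reading at 7.2 min gives 0.0229 min⁻¹ by the same reckoning, so these two readings of the alder run give nearly the same constant. The cedar run, charged with 15.0 mM of target, makes 23.5 mM by 18 min against 22.9 mM in the larch run, so I apply no correction for target.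

Now I draw the oak curve. Its slope at the start is the constant times the charge, 0.398 mM min⁻¹. By 18 min the reckoning leaves 11.2 mM of substrate, so the slope has eased to 0.262 mM min⁻¹. Target in the oak run then stands, in this reckoning, at 5.80 mM, which is 34.4% of the charge. The reckoned curve shows no knee in this time, since its half-conversion comes at 29.6 min, later than 18 min. The level this reckoned curve heads for is the substrate charge of 17.0 mM.

The forecast gives 0.6 for the substrate order, −0.25 for the reagent order, faster for the birch run and 48% for the oak run, reading that “the alder curve suggests saturation”. My reckoning differs: I read the same curve as first order, and my 34.4% is lower than the forecast's figure.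

The flask gives 0.79 for the substrate order, −0.10 for the reagent order, faster for the birch run, at 3.3 times the larch rate where both hold the same amount of substrate, and 31.3% for the oak run.

    free catalyst + substrate → catalyst-substrate complex (1506 M⁻¹ min⁻¹)
    catalyst-substrate complex + reagent → target + free catalyst (3984 M⁻¹ min⁻¹)
    catalyst-substrate complex → spent catalyst + substrate (0.2358 min⁻¹)
    substrate + reagent ⇌ idle substrate-reagent adduct, settled at all times (45.00 M⁻¹)

The oak result, turned back through the same logarithm, gives a constant of 0.0209 min⁻¹, which is 89.3% of the alder constant. That constant is lower than the 0.151 min⁻¹ of the first step on the catalyst charge because substrate is parked as idle substrate-reagent adduct: with the parking taken away, the oak run reaches 92.2% instead of 31.3%. In the alder run, 0.0234 min⁻¹ puts target at half of the substrate charged at 29.6 min, and the simulation gives 29.5 min.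

Readings and results were computed from invented constants; the scatter is artificial.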